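The 1,4-dioxane ring (O1, C2 aryl, C3 methyl, O4, C4a, C8a; allyl on C7 of the benzo ring) is traced back by deleting O4. What remains is the furan ring of a 2-aryl-3-methyl-2,3-dihydrobenzofuran whose C3 is a benzylic carbon bearing the methyl group and whose fused aryl carbon has O1 ortho to it. Step 5 exploits exactly this: a C3 hydroperoxide rearranges under acid with shift of that aryl carbon to oxygen, forging C4a–O4 and enlarging furan to dioxane in one operation. The precursor is (2R)-6-bromo-3-hydroperoxy-3-methyl-2-(3,4,5-trimethoxyphenyl)-2,3-dihydrobenzofuran; the bromide later becomes the allyl group.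

Key step: step 5

Assumption: which antipode of the Ph-pybox ligand gives the S ether 6 in step 2 is settled in a pilot run; both antipodes are commercial and the one giving (S)-6 is used.

Step 1
Reactants: 1 3,4,5-trimethoxybenzaldehyde; 2 ethynylmagnesium bromide
Product: 4 rac-1-(3,4,5-trimethoxyphenyl)prop-2-yn-1-yl acetate, via bromomagnesium propargylic alkoxide 3 (not isolated)
Conditions: 2, THF, 0 °C; then Ac2O, 0 °C to rt; H2O
Reagents that add atoms: acetic anhydride, CC(=O)OC(C)=O
Why: Acetylide Grignard 1,2-addition to the aldehyde followed by acylation of the bromomagnesium alkoxide in the same flask is routine and should give the racemic propargylic acetate, whose configuration does not matter because step 2 passes through a planar copper allenylidene.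

Step 2
Reactants: 4 rac-1-(3,4,5-trimethoxyphenyl)prop-2-yn-1-yl acetate; 5 5-bromo-2-iodophenol
Product: 6 4-bromo-1-iodo-2-{[(1S)-1-(3,4,5-trimethoxyphenyl)prop-2-yn-1-yl]oxy}benzene
Conditions: [Cu(MeCN)4]BF4 (5 mol %), Ph-pybox (single antipode, 6 mol %), i-Pr2NEt, MeOH, −20 °C
Reagents that add atoms: none
Why: Copper-catalysed enantioselective propargylic substitution: the copper acetylide of 4 expels acetate to give a copper allenylidene, the phenoxide of 5 adds to its γ-carbon inside the chiral pybox pocket so that the ligand alone sets the C–O stereocentre (S in 6, the same spatial arrangement that is called R at C2 from 7 onwards because the CIP ranking of the neighbours changes on ring closure), the phenoxide outruns methanol as nucleophile, and monovalent copper at −20 °C leaves the C–I and C–Br bonds alone.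

Step 3
Reactants: 6 4-bromo-1-iodo-2-{[(1S)-1-(3,4,5-trimethoxyphenyl)prop-2-yn-1-yl]oxy}benzene
Product: 7 (2R)-6-bromo-3-methylidene-2-(3,4,5-trimethoxyphenyl)-2,3-dihydro-1-benzofuran
Conditions: Bu3SnH (slight excess), Et3B (cat.), air, PhMe, 0 °C; KF work-up, Et3N-deactivated silica
Reagents that add atoms: none
Why: Tin hydride radical chain cyclisation: iodine abstraction, far faster than bromine abstraction, gives the aryl radical, which closes 5-exo-dig onto the alkyne before the vinyl radical is quenched by Bu3SnH, the stereocentre is not part of any bond change, and the low temperature with a base-buffered work-up should keep the exocyclic alkene from shifting into the ring, so 7 is taken on at once.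

Step 4
Reactants: 7 (2R)-6-bromo-3-methylidene-2-(3,4,5-trimethoxyphenyl)-2,3-dihydro-1-benzofuran
Product: 9 (2R)-6-bromo-3-hydroperoxy-3-methyl-2-(3,4,5-trimethoxyphenyl)-2,3-dihydro-1-benzofuran (both C3 epimers), via triethylsilyl peroxide 8 (not isolated)
Conditions: Co(acac)2 (10 mol %), O2 (1 atm), Et3SiH, ClCH2CH2Cl, rt; then K2CO3, MeOH, 0 °C; neutral silica
Reagents that add atoms: dioxygen, O=O
Why: Mukaiyama–Isayama hydroperoxysilylation: a cobalt hydride passes a hydrogen atom to the CH2 terminus to give the tertiary benzylic C3 radical, which is trapped by O2 much faster than it can lose hydrogen and is then silylated, and mild methanolysis frees the hydroperoxide; C3 forms as both epimers, which is harmless because C3 is flattened in step 5, and C2 is untouched.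

Step 5
Reactants: 9 (2R)-6-bromo-3-hydroperoxy-3-methyl-2-(3,4,5-trimethoxyphenyl)-2,3-dihydro-1-benzofuran
Product: 10 (2R)-7-bromo-3-methyl-2-(3,4,5-trimethoxyphenyl)-2,3-dihydro-1,4-benzodioxin-3-ol (hemiketal, both C3 anomers)
Conditions: TFA (2 equiv), H2O (3 equiv), CH2Cl2, −20 °C, brief; cold pH 7 buffer; crude product used directly
Reagents that add atoms: water, O
Why: Proposed new method: protonation of the terminal peroxide oxygen lets water leave while the fused aryl carbon (C3a of the benzofuran, C4a of the product) shifts from C3 to the inner oxygen through an arenium-like bridged transition state, giving the C3 oxocarbenium ion stabilised by the new O4, which water captures as hemiketal 10. The closest known reaction type is the Hock rearrangement of cumene hydroperoxide and its ring-expanding form on benzo-fused cycloalkyl hydroperoxides such as tetralin hydroperoxide; its use on a 3-hydroperoxy-2,3-dihydrobenzofuran with an oxygenated C2 as rival migrating group is the untested part. The dioxane ring is closed by ring expansion, that is by a 1,2-shift that inserts O4 into the C3–C3a bond of the furan ring, not by cyclisation of a chain. No stereocentre is set under control: C3 becomes an anomeric hemiketal carbon that is erased in step 6, and C2 takes no part and stays R. The selectivity needed is migration of the aryl carbon and not of C2 or methyl; it rests on O1 standing ortho to the migrating carbon, where its p lone pair stabilises the arenium-like transition state while lying perpendicular to the C2–C3 bond and so giving little help to a shift of C2, on the low migratory aptitude of methyl, and on the para bromine retarding only mildly. Cold, short, wet acid lets water intercept the cation before it can lose the C2 proton and limits loss of hydrogen peroxide from C3.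

Step 6
Reactants: 10 (2R)-7-bromo-3-methyl-2-(3,4,5-trimethoxyphenyl)-2,3-dihydro-1,4-benzodioxin-3-ol
Product: 11 (2R,3S)-7-bromo-3-methyl-2-(3,4,5-trimethoxyphenyl)-2,3-dihydro-1,4-benzodioxine
Conditions: Et3SiH (excess, premixed), then BF3·OEt2, CH2Cl2, −78 °C to −40 °C
Reagents that add atoms: none
Why: Ionic hydrogenation of a hemiketal: BF3 ionises 10 to the C3 oxocarbenium ion stabilised by O4, the C2 aryl group lies pseudoaxial to escape allylic strain with the C3 methyl, and Et3SiH delivers hydride to the face opposite the aryl group, which sets C3 as S with the methyl cis to the aryl; silane present in excess before the Lewis acid is added at −78 °C should capture the cation before it can lose the C2 proton.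

Step 7
Reactants: 11 (2R,3S)-7-bromo-3-methyl-2-(3,4,5-trimethoxyphenyl)-2,3-dihydro-1,4-benzodioxine; 12 allyltributylstannane
Product: 13 (2R,3S)-3-methyl-7-(prop-2-en-1-yl)-2-(3,4,5-trimethoxyphenyl)-2,3-dihydro-1,4-benzodioxine (CNP0000093.1)
Conditions: 12, Pd(PPh3)4 (5 mol %), PhMe, 110 °C
Reagents that add atoms: none
Why: Migita–Kosugi–Stille coupling: oxidative addition of zerovalent palladium to the aryl bromide, allyl transfer from tin and reductive elimination are routine for alkoxy-substituted bromoarenes, and neither stereocentre nor any ether is touched.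

Compound list
1 | 3,4,5-trimethoxybenzaldehyde | COc1cc(C=O)cc(OC)c1OC | starting material
2 | ethynylmagnesium bromide | C#C[Mg]Br | starting material
3 | bromomagnesium 1-(3,4,5-trimethoxyphenyl)prop-2-yn-1-olate (racemic) | C#CC(O[Mg]Br)c1cc(OC)c(OC)c(OC)c1 | intermediate
4 | rac-1-(3,4,5-trimethoxyphenyl)prop-2-yn-1-yl acetate | C#CC(OC(C)=O)c1cc(OC)c(OC)c(OC)c1 | intermediate
5 | 5-bromo-2-iodophenol | Oc1cc(Br)ccc1I | starting material
6 | 4-bromo-1-iodo-2-{[(1S)-1-(3,4,5-trimethoxyphenyl)prop-2-yn-1-yl]oxy}benzene | Brc1ccc(I)c(c1)O[C@H](c1cc(OC)c(OC)c(OC)c1)C#C | intermediate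
7 | (2R)-6-bromo-3-methylidene-2-(3,4,5-trimethoxyphenyl)-2,3-dihydro-1-benzofuran | Brc1ccc2c(c1)O[C@H](c1cc(OC)c(OC)c(OC)c1)C2=C | intermediate
8 | triethylsilyl (2R)-6-bromo-3-methyl-2-(3,4,5-trimethoxyphenyl)-2,3-dihydro-1-benzofuran-3-yl peroxide (both C3 epimers) | Brc1ccc2c(c1)O[C@H](c1cc(OC)c(OC)c(OC)c1)C2(C)OO[Si](CC)(CC)CC | intermediate
9 | (2R)-6-bromo-3-hydroperoxy-3-methyl-2-(3,4,5-trimethoxyphenyl)-2,3-dihydro-1-benzofuran (both C3 epimers) | Brc1ccc2c(c1)O[C@H](c1cc(OC)c(OC)c(OC)c1)C2(C)OO | intermediate
10 | (2R)-7-bromo-3-methyl-2-(3,4,5-trimethoxyphenyl)-2,3-dihydro-1,4-benzodioxin-3-ol (both C3 anomers) | Brc1ccc2c(c1)O[C@H](c1cc(OC)c(OC)c(OC)c1)C(C)(O)O2 | intermediate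
11 | (2R,3S)-7-bromo-3-methyl-2-(3,4,5-trimethoxyphenyl)-2,3-dihydro-1,4-benzodioxine | Brc1ccc2c(c1)O[C@H](c1cc(OC)c(OC)c(OC)c1)[C@H](C)O2 | intermediate
12 | allyltributylstannane | C=CC[Sn](CCCC)(CCCC)CCCC | starting material
13 | (2R,3S)-3-methyl-7-(prop-2-en-1-yl)-2-(3,4,5-trimethoxyphenyl)-2,3-dihydro-1,4-benzodioxine | C=CCc1ccc2c(c1)O[C@H](c1cc(OC)c(OC)c(OC)c1)[C@H](C)O2 | target

Total step count: 7. Longest linear sequence: 7 steps (1 to 13).

Steps most likely to fail

1. Step 5 (carries the label). What may go wrong: migration of C2 or of methyl instead of the aryl carbon; heterolysis of the C3–O bond with loss of hydrogen peroxide and proton loss, which aromatises the furan ring; or proton loss from C2 of the oxocarbenium ion and reprotonation, which erodes the C2 configuration. The fallback uses known chemistry only, sets out from 1 (with 5 entering later) and returns to the route at 11, after which step 7 follows unchanged. EtMgBr addition to 1 (THF, 0 °C) gives 1-(3,4,5-trimethoxyphenyl)propan-1-ol F1. TsOH-catalysed dehydration (PhMe, reflux, water removal) gives 1,2,3-trimethoxy-5-[(1E)-prop-1-en-1-yl]benzene F2. Shi epoxidation with the enantiomer of the fructose-derived ketone (made from L-sorbose), Oxone, buffered MeCN/H2O, 0 °C, should give (2S,3S)-2-methyl-3-(3,4,5-trimethoxyphenyl)oxirane F3. Opening of F3 by the caesium phenoxide of 5 (Cs2CO3, DMF, 60 °C) at the benzylic carbon with inversion should give (1R,2S)-1-(5-bromo-2-iodophenoxy)-1-(3,4,5-trimethoxyphenyl)propan-2-ol F4. Intramolecular Ullmann etherification at the C–I bond (CuI, 1,10-phenanthroline, Cs2CO3, PhMe, 110 °C) forms O4–C4a with retention at C3 and closes the dioxane ring to 11.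

2. Step 6. What may go wrong: hydride delivery to the face of the cation that carries the aryl group (trans isomer); deprotonation of the cation at C2 followed by reprotonation (loss of enantiopurity); or reduction of the ring-opened keto phenol instead of the cyclic cation. The fallback sets out from 10 and returns at 11, replacing cation reduction by carbonyl reduction and stereospecific ring closure. K-Selectride (THF, −78 °C) reduces the ring-opened keto phenoxide under non-chelating Felkin–Anh control and should give the threo alcohol (1R,2R)-1-(5-bromo-2-hydroxyphenoxy)-1-(3,4,5-trimethoxyphenyl)propan-2-ol F5. Intramolecular Mitsunobu etherification (PPh3, DIAD, THF, 0 °C) then forms O4–C3 with inversion, giving the cis compound 11.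

3. Step 2. What may go wrong: insufficient enantiofacial discrimination with the hindered, weakly nucleophilic ortho-iodophenoxide, or capture of the allenylidene by methanol. The fallback sets out from 4 and returns at 6, replacing asymmetric catalysis by resolution and stereospecific substitution. Enantioselective butanolysis of racemic 4 with immobilised Candida antarctica lipase B (n-BuOH, MTBE, rt) should release, by the Kazlauskas rule, (1R)-1-(3,4,5-trimethoxyphenyl)prop-2-yn-1-ol F6, which is separated from the unreacted S acetate. Mitsunobu etherification of F6 with 5 (PPh3, DIAD, PhMe, 0 °C) proceeds with inversion and should give (S)-6.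

Further compounds
F1 | step 5 | 1-(3,4,5-trimethoxyphenyl)propan-1-ol (racemic) | CCC(O)c1cc(OC)c(OC)c(OC)c1
F2 | step 5 | 1,2,3-trimethoxy-5-[(1E)-prop-1-en-1-yl]benzene | C/C=C/c1cc(OC)c(OC)c(OC)c1
F3 | step 5 | (2S,3S)-2-methyl-3-(3,4,5-trimethoxyphenyl)oxirane | O1[C@@H](c2cc(OC)c(OC)c(OC)c2)[C@@H]1C
F4 | step 5 | (1R,2S)-1-(5-bromo-2-iodophenoxy)-1-(3,4,5-trimethoxyphenyl)propan-2-ol | Brc1ccc(I)c(c1)O[C@H](c1cc(OC)c(OC)c(OC)c1)[C@H](C)O
F5 | step 6 | (1R,2R)-1-(5-bromo-2-hydroxyphenoxy)-1-(3,4,5-trimethoxyphenyl)propan-2-ol | Brc1ccc(O)c(c1)O[C@H](c1cc(OC)c(OC)c(OC)c1)[C@@H](C)O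
F6 | step 2 | (1R)-1-(3,4,5-trimethoxyphenyl)prop-2-yn-1-ol | O[C@@H](c1cc(OC)c(OC)c(OC)c1)C#C
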